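**Strategy**

The target is a (2S)-flavanone, and everything rests on the O1–C2 bond of ring C (O1, C2, C3, C4, C4a, C8a). C2, the only stereocentre, sits beta to the C4 ketone and carries the ring oxygen, so ring C is the oxa-Michael adduct of a 2'-hydroxychalcone. A chalcone isomerase closes this last ring and sets (2S) in one operation, which no small reagent does selectively on an unactivated chalcone. The precursor is an achiral (E)-chalcone whose only free ortho-hydroxyl is the one next to the benzyl-bearing carbon; the other ortho oxygen stays a methyl ether until the final step. The chalcone arises by ortho-quinone-methide benzylation and Claisen–Schmidt condensation.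

Key step: step 3

Remark on the chemistry: compound 2 is taken as a catalogue compound, and the isomerase is assumed to accept the 6'-O-methylated, 3'-benzylated chalcone 7, if necessary as a variant evolved on this substrate.

**Route**

Step 1
Reactants: 1 1-(6-hydroxy-2,3,4-trimethoxyphenyl)ethan-1-one; 2 2-(hydroxymethyl)-4-methoxyphenol
Product: 4 1-[2-hydroxy-3-(2-hydroxy-5-methoxybenzyl)-4,5,6-trimethoxyphenyl]ethan-1-one, via ortho-quinone methide 3 (not isolated)
Conditions: ZnCl2 (1.5 equiv), 1,4-dioxane, 80 °C; 2 added slowly to 1 (2 equiv)
Reagents that add atoms: none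
Why: Lewis-acid-promoted loss of water from 2 gives the ortho-quinone methide 3, which is trapped in a Friedel–Crafts-type conjugate addition (ortho-hydroxybenzylation) by the only unsubstituted carbon of ring A in 1, a position activated by an ortho hydroxyl, an ortho methoxy and a para methoxy group and only meta to the acetyl group; the excess of 1 and the slow addition of 2 are meant to suppress self-condensation of 2.

Step 2
Reactants: 4 1-[2-hydroxy-3-(2-hydroxy-5-methoxybenzyl)-4,5,6-trimethoxyphenyl]ethan-1-one; 5 benzaldehyde
Product: 7 (E)-1-[2-hydroxy-3-(2-hydroxy-5-methoxybenzyl)-4,5,6-trimethoxyphenyl]-3-phenylprop-2-en-1-one, via aldol adduct 6 (not isolated)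
Conditions: 5 (1.5 equiv), KOH (50% aq, excess), EtOH, 0 °C to rt; then 1 M HCl
Reagents that add atoms: none
Why: Claisen–Schmidt aldol condensation, in which the methyl ketone enolate adds to benzaldehyde and aldol 6 loses water (E1cB) to the conjugated, thermodynamically favoured (E)-enone, as is routine for 2'-hydroxy-6'-methoxyacetophenones; the chalcone is to be purified free of any racemic flavanone formed by base before it meets the enzyme.

Step 3
Reactants: 7 (E)-1-[2-hydroxy-3-(2-hydroxy-5-methoxybenzyl)-4,5,6-trimethoxyphenyl]-3-phenylprop-2-en-1-one
Product: 8 (2S)-8-(2-hydroxy-5-methoxybenzyl)-5,6,7-trimethoxy-2-phenyl-2,3-dihydro-4H-chromen-4-one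
Conditions: recombinant chalcone isomerase (EC 5.5.1.6, legume-type enzyme that also accepts 6'-deoxychalcones, or a variant evolved on 7), 50 mM potassium phosphate pH 7.0, 10% DMSO, 30 °C
Reagents that add atoms: none
Why: The isomerase binds the (E)-chalcone in its cleft, where the phenoxide of the C2' hydroxyl (ionised with the help of the active-site hydrogen-bond network) adds to C-beta of the enone while C-alpha is protonated through enzyme-bound water, i.e. an enzyme-catalysed intramolecular oxa-Michael addition. This is the native reaction type of the enzyme class, the conversion of 2'-hydroxychalcones into (2S)-flavanones, applied here to a more heavily substituted member of the same substrate class. Ring C closes in the 6-endo-trig mode with formation of the O1–C2 bond. The new stereocentre C2 is set by the catalyst alone: the pocket holds the enone so that the oxygen can reach only the Si face of C-beta, which corresponds to 2S. The step needs enantioselectivity, a single site of closure, and a rate well above that of the uncatalysed racemic closure; the substrate secures the site, because the only free hydroxyl ortho to the carbonyl is the one next to the benzyl-bearing carbon (the other ortho oxygen is a methyl ether and the phenol of the benzyl ring could only close a ten-membered ring). The same methyl ether removes the free 6'-hydroxyl that drives spontaneous closure, so the background reaction at pH 7 should stay slow and the enantiomeric purity should reflect the enzyme.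

Step 4
Reactants: 8 (2S)-8-(2-hydroxy-5-methoxybenzyl)-5,6,7-trimethoxy-2-phenyl-2,3-dihydro-4H-chromen-4-one
Product: 10 (2S)-5-hydroxy-8-(2-hydroxy-5-methoxybenzyl)-6,7-dimethoxy-2-phenyl-2,3-dihydro-4H-chromen-4-one, via bis(dichloroboryl) ether 9 (not isolated)
Conditions: BCl3 (1 M in CH2Cl2, 3 equiv), CH2Cl2, −78 to 0 °C, short reaction time; then ice-water
Reagents that add atoms: none
Why: Chelation-controlled ether cleavage, in which BCl3 bridges the C4 carbonyl and the peri C5 oxygen in a six-membered chelate so that chloride removes only that methyl group, while the methyl ethers at C6, C7 and on the benzyl ring lack this activation at low temperature; the free phenol is only borylated and is restored on hydrolysis, and the short, cold reaction is meant to leave the C2 stereocentre untouched.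

**Compound list**

1 | 1-(6-hydroxy-2,3,4-trimethoxyphenyl)ethan-1-one | CC(=O)c1c(O)cc(OC)c(OC)c1OC | starting material
2 | 2-(hydroxymethyl)-4-methoxyphenol | COc1ccc(O)c(CO)c1 | starting material
3 | 4-methoxy-6-methylidenecyclohexa-2,4-dien-1-one (ortho-quinone methide, transient) | COC1=CC(=C)C(=O)C=C1 | intermediate
4 | 1-[2-hydroxy-3-(2-hydroxy-5-methoxybenzyl)-4,5,6-trimethoxyphenyl]ethan-1-one | CC(=O)c1c(O)c(Cc2cc(OC)ccc2O)c(OC)c(OC)c1OC | intermediate
5 | benzaldehyde | O=Cc1ccccc1 | starting material
6 | 3-hydroxy-1-[2-hydroxy-3-(2-hydroxy-5-methoxybenzyl)-4,5,6-trimethoxyphenyl]-3-phenylpropan-1-one (racemic aldol adduct, transient) | O=C(CC(O)c1ccccc1)c1c(O)c(Cc2cc(OC)ccc2O)c(OC)c(OC)c1OC | intermediate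
7 | (E)-1-[2-hydroxy-3-(2-hydroxy-5-methoxybenzyl)-4,5,6-trimethoxyphenyl]-3-phenylprop-2-en-1-one | O=C(/C=C/c1ccccc1)c1c(O)c(Cc2cc(OC)ccc2O)c(OC)c(OC)c1OC | intermediate
8 | (2S)-8-(2-hydroxy-5-methoxybenzyl)-5,6,7-trimethoxy-2-phenyl-2,3-dihydro-4H-chromen-4-one | COc1ccc(O)c(Cc2c(OC)c(OC)c(OC)c3c2O[C@H](c2ccccc2)CC3=O)c1 | intermediate
9 | (2S)-5-(dichloroboryloxy)-8-[2-(dichloroboryloxy)-5-methoxybenzyl]-6,7-dimethoxy-2-phenyl-2,3-dihydro-4H-chromen-4-one (transient) | COc1ccc(OB(Cl)Cl)c(Cc2c(OC)c(OC)c(OB(Cl)Cl)c3c2O[C@H](c2ccccc2)CC3=O)c1 | intermediate
10 | (2S)-5-hydroxy-8-(2-hydroxy-5-methoxybenzyl)-6,7-dimethoxy-2-phenyl-2,3-dihydro-4H-chromen-4-one | COc1ccc(O)c(Cc2c(OC)c(OC)c(O)c3c2O[C@H](c2ccccc2)CC3=O)c1 | target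

**Count**

Total step count: 4. Longest linear sequence: 4 steps (1 to 4 to 7 to 8 to 10).

**Steps most likely to fail**

Step 3. The enzyme may turn over the hexasubstituted, 6'-O-methylated chalcone too slowly, since its natural substrates carry a free hydroxyl or no substituent at C6' and no benzyl group at C3'. The conversion would then stall, or the slow uncatalysed closure would erode the enantiomeric purity. The fallback uses known chemistry and sets the stereocentre on the closed ring instead. It sets out from 4 and comes back at 8.
- Compound 4 is formylated at the methyl group with ethyl formate and NaH in THF and cyclodehydrated in the same pot with HCl in MeOH. This should give the chromone 8-(2-hydroxy-5-methoxybenzyl)-5,6,7-trimethoxy-4H-chromen-4-one F1.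
- Phenylboronic acid is then added to F1 in an enantioselective conjugate addition. The catalyst is Pd(OCOCF3)2 with the antipode of 4-tert-butyl-2-(pyridin-2-yl)-4,5-dihydrooxazole that delivers 2S, with NH4PF6 and water in 1,2-dichloroethane at 60 °C. This should give 8.

Step 1. Self-condensation of the ortho-quinone methide, or a second benzylation on the methoxyphenol ring of the product, may outrun attack by the acyl-bearing ring of 1. The fallback forms the diarylmethane on an acyl-free, far more nucleophilic ring and installs the acetyl group afterwards. It sets out from 2 and comes back at 4.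
- Compound 2 is added slowly to an excess of commercial 3,4,5-trimethoxyphenol F2 (two equivalent ortho positions) with ZnCl2 in dioxane. This should give 2-(2-hydroxy-5-methoxybenzyl)-3,4,5-trimethoxyphenol F3.
- Friedel–Crafts (Fries-type) C-acetylation of F3 with acetic acid and BF3·OEt2 at 70 °C should then take place at the last free position of ring A, ortho to its hydroxyl, and give 4.

Step 4. The Lewis acid may open ring C by a retro-oxa-Michael process, with loss of configuration at C2 and reclosure through the newly freed hydroxyl, or it may cleave a second methyl ether. The fallback moves the demethylation to a stage without a stereocentre. It sets out from 7 and comes back at 10.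
- BCl3 in CH2Cl2 at −78 to 0 °C should cleave the methyl ether ortho to the carbonyl of the chalcone and give (E)-1-[2,6-dihydroxy-3-(2-hydroxy-5-methoxybenzyl)-4,5-dimethoxyphenyl]-3-phenylprop-2-en-1-one F4.
- F4 is then closed by the chalcone isomerase at pH 6.5 with a high enzyme loading, so that no reagent touches the flavanone after C2 is set; F4 belongs to the native 6'-hydroxychalcone class.
- The price is that the site of closure then rests on the enzyme pocket alone. Closure through the other hydroxyl and the faster spontaneous closure would have to be controlled and the isomer removed by chromatography.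

**Further compounds**

F1 | step 3 | 8-(2-hydroxy-5-methoxybenzyl)-5,6,7-trimethoxy-4H-chromen-4-one | COc1ccc(O)c(Cc2c(OC)c(OC)c(OC)c3c2OC=CC3=O)c1
F2 | step 1 | 3,4,5-trimethoxyphenol | COc1cc(O)cc(OC)c1OC
F3 | step 1 | 2-(2-hydroxy-5-methoxybenzyl)-3,4,5-trimethoxyphenol | COc1ccc(O)c(Cc2c(O)cc(OC)c(OC)c2OC)c1
F4 | step 4 | (E)-1-[2,6-dihydroxy-3-(2-hydroxy-5-methoxybenzyl)-4,5-dimethoxyphenyl]-3-phenylprop-2-en-1-one | O=C(/C=C/c1ccccc1)c1c(O)c(Cc2cc(OC)ccc2O)c(OC)c(OC)c1O
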